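**Retrosynthetic overview**

1. Target 28 ⇐ cis-semi-reduction of the C15≡C16 alkyne of dienyne 27 ⇐ Sonogashira coupling (C16–C17) of enynol 25 with 4-bromobutenolide 26; the E C13=C14 alkene ⇐ Horner–Wadsworth–Emmons reaction of phosphonate 20 with silylpropynal 21; C12–C13 ⇐ alkylation of phosphonoacetate 18 with iodide 17.
2. Iodide 17 ⇐ decalin ester 15 ⇐ closure of ring B at C9–C10 from the monocyclic allenoate 14 (key step).
3. Feature used: C10 is a quaternary ring-fusion carbon that can be generated as the tertiary radical of a 2,6,6-trimethylcyclohexene (ring A, C5 already stereodefined), and C9 is the central carbon of a C8=C9=C11 allenoate. Joining C9 to C10 closes ring B, leaves the C8=C9 alkene in the ring and leaves C11–C12 as an acetate arm.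
4. Allenoate 14 ⇐ propargylic carbonate 13 (palladium/formate) ⇐ (S)-dihydro-α-ionone 9 + methyl propiolate 10; ketone 9 ⇐ racemic α-ionone 1 by crystallisation of one α-ionol diastereomer, lipase resolution, oxidation and 1,4-reduction.
5. Ring order: ring A is bought with α-ionone, ring B is closed in step 10, the butenolide ring is attached intact in step 17.

Key step: step 10

Atom labels: decalin C1 to C10 (C4 gem-dimethyl, C5 ring-fusion CH, C8=C9 alkene, C10 methylated ring fusion); chain C11 to C16 outward from C9, with C13a the hydroxymethyl carbon on C13; lactone C17 to C20 (C19 carbonyl, C20 OCH2).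

Assumption: the α-ionol diastereomer whose 4-nitrobenzoate crystallises is taken to be the (1S*,2R*) pair, and the lipase is taken to acetylate its (2R) enantiomer. If the (1S*,2S*) pair crystallises instead, the (1S) ring sits in the unreacted (2S) alcohol, which then enters step 6 directly and step 5 falls away.

**Step 1**
Reactants: 1 racemic α-ionone, (3E)-4-(2,6,6-trimethylcyclohex-2-en-1-yl)but-3-en-2-one
Product: 2 α-ionol, (3E)-4-(2,6,6-trimethylcyclohex-2-en-1-yl)but-3-en-2-ol (all four stereoisomers)
Conditions: NaBH4, CeCl3·7H2O, MeOH, 0 °C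
Reagents that add atoms: none
Why: Luche reduction delivers hydride 1,2 to the enone carbonyl only, and no stereocontrol is needed because the isomers are sorted in the next three steps.

**Step 2**
Reactants: 2 α-ionol (four stereoisomers)
Product: 3 rac-(2R*,3E)-4-[(1S*)-2,6,6-trimethylcyclohex-2-en-1-yl]but-3-en-2-yl 4-nitrobenzoate
Conditions: 4-nitrobenzoyl chloride, pyridine, 4-(dimethylamino)pyridine (cat.), CH2Cl2, 0 °C to rt; then fractional crystallisation from hexane
Reagents that add atoms: 4-nitrobenzoyl chloride, O=C(Cl)c1ccc(cc1)[N+](=O)[O-]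
Why: Acylation of a secondary allylic alcohol with an acid chloride is routine, and the 4-nitrobenzoate is chosen because one racemic diastereomer should crystallise selectively, which sorts the relative configuration of ring and carbinol centres without chromatography.

**Step 3**
Reactants: 3 rac-(1S*,2R*) 4-nitrobenzoate
Product: 4 rac-(2R*,3E)-4-[(1S*)-2,6,6-trimethylcyclohex-2-en-1-yl]but-3-en-2-ol
Conditions: K2CO3 (cat.), MeOH, rt
Reagents that add atoms: none
Why: Base-catalysed transesterification of an activated aryl ester frees the allylic alcohol without touching either stereocentre.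

**Step 4**
Reactants: 4 rac-(1S*,2R*)-α-ionol
Product: 5 (2R,3E)-4-[(1S)-2,6,6-trimethylcyclohex-2-en-1-yl]but-3-en-2-yl acetate
Conditions: Burkholderia cepacia lipase (lipase PS), vinyl acetate, t-BuOMe, rt, stopped near half conversion; chromatography
Reagents that add atoms: vinyl acetate, CC(=O)OC=C
Why: Lipase-catalysed kinetic resolution by transesterification should acylate the (2R) methyl carbinol (large alkenyl against small methyl) far faster than the (2S) one, and because the relative configuration is fixed in 4 this also selects the (1S) ring centre.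

**Step 5**
Reactants: 5 (1S,2R)-α-ionyl acetate
Product: 6 (2R,3E)-4-[(1S)-2,6,6-trimethylcyclohex-2-en-1-yl]but-3-en-2-ol
Conditions: K2CO3 (cat.), MeOH, rt
Reagents that add atoms: none
Why: Mild methanolysis of the acetate, under which the doubly allylic ring C–H of the alcohol is not acidic and cannot epimerise.

**Step 6**
Reactants: 6 (1S,2R)-α-ionol
Product: 7 (S)-α-ionone, (3E)-4-[(1S)-2,6,6-trimethylcyclohex-2-en-1-yl]but-3-en-2-one
Conditions: MnO2 (excess), CH2Cl2, rt
Reagents that add atoms: none
Why: MnO2 oxidises allylic alcohols selectively under neutral heterogeneous conditions, which avoids γ-deprotonation of the enone and so keeps the ring stereocentre.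

**Step 7**
Reactants: 7 (S)-α-ionone
Product: 9 (S)-dihydro-α-ionone i.e. 4-[(1S)-2,6,6-trimethylcyclohex-2-en-1-yl]butan-2-one, via triethylsilyl enol ether 8 (not isolated)
Conditions: Et3SiH, RhCl(PPh3)3 (monovalent rhodium, 1 mol%), benzene, 50 °C; then K2CO3 (cat.), MeOH, rt
Reagents that add atoms: none
Why: Rhodium-catalysed 1,4-hydrosilylation of an enone with a monohydrosilane reduces only the conjugated C=C, leaving the trisubstituted ring alkene and the adjacent stereocentre untouched, and methanolysis of the silyl enol ether releases the saturated ketone.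

**Step 8**
Reactants: 9 (S)-dihydro-α-ionone; 10 methyl propiolate
Product: 13 methyl 4-[(methoxycarbonyl)oxy]-4-methyl-6-[(1S)-2,6,6-trimethylcyclohex-2-en-1-yl]hex-2-ynoate (both C4 epimers), via lithium methyl propiolate 11 (not isolated), via lithium propargylic alkoxide 12 (not isolated)
Conditions: 10, LiN(SiMe3)2, THF, −78 °C; then 9, −78 °C; then ClCO2Me, −78 to 0 °C
Reagents that add atoms: methyl chloroformate, COC(=O)Cl
Why: 1,2-Addition of a lithium acetylide to the ketone at −78 °C followed by O-acylation of the tertiary lithium alkoxide in the same flask, which is easier than acylating the isolated tertiary alcohol; the new carbinol centre needs no control because it becomes an allene terminus.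

**Step 9**
Reactants: 13 propargylic methyl carbonate
Product: 14 methyl 4-methyl-6-[(1S)-2,6,6-trimethylcyclohex-2-en-1-yl]hexa-2,3-dienoate (both allene epimers)
Conditions: Pd(PPh3)4 (zerovalent palladium, 5 mol%), HCO2H, Et3N, THF, rt
Reagents that add atoms: none
Why: Palladium-catalysed formate hydrogenolysis of a tertiary propargylic carbonate: SN2' oxidative addition gives an allenylpalladium species, the formate loses CO2 to give the hydride, and reductive elimination places H on the ester-bearing carbon to give the 2,3-allenoate.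

**Step 10**
Reactants: 14 allenoate (both allene epimers)
Product: 15 methyl 2-[(4aS,8aS)-2,5,5,8a-tetramethyl-3,4,4a,5,6,7,8,8a-octahydronaphthalen-1-yl]acetate
Conditions: Fe(acac)3 (trivalent iron, 0.5 equiv), PhSiH3 (2.5 equiv), EtOH/HOCH2CH2OH 5:1, 0.02 M, 60 °C, argon
Reagents that add atoms: none
Why: Proposed new method: the iron hydride formed from Fe(acac)3 and PhSiH3 should transfer a hydrogen atom to C1 of the electron-rich C1=C10 ring alkene (Markovnikov sense), and the tertiary, nucleophilic C10 radical should add to C9, the β-carbon of the C9=C11–CO2Me unit of the allenoate, to give an ester-stabilised allyl radical over C8–C9–C11 that divalent iron reduces to the dienolate, which ethanol protonates kinetically at C11 so that the tetrasubstituted C8=C9 alkene stays in the ring. The closest known reaction type is the hydrogen-atom-transfer-initiated reductive coupling and Giese-type cyclization of unactivated alkenes onto acrylates and enones under the same Fe(acac)3/PhSiH3 conditions; what has not been shown is an allenoate attacked at its central carbon as the acceptor. Ring B closes in a six-membered mode that is exo with respect to the conjugated C9=C11 bond, whose p orbital at C9 lies in the plane of the tether, while the alternative 5-exo attack at C8 would join two fully substituted carbons and leave a vinyl radical. The new stereocentre C10 is controlled by C5: in a chair-like transition state with the C5–C6 tether equatorial on ring A the C9–C10 bond forms equatorially and the C10 methyl ends axial and anti to H5 (trans-decalin), as in the second ring closure of radical polyene cyclizations, and C5 from (S)-α-ionone fixes the absolute sense. The step needs hydrogen-atom transfer to the ring alkene ahead of the electron-poor allene, which the electrophilic character of the metal hydride and high dilution should secure, and it needs no control of the allene axis because both epimers give the same C10 radical and the axis is destroyed.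

**Step 11**
Reactants: 15 decalin methyl ester
Product: 16 2-[(4aS,8aS)-2,5,5,8a-tetramethyl-3,4,4a,5,6,7,8,8a-octahydronaphthalen-1-yl]ethan-1-ol
Conditions: LiAlH4, THF, 0 °C
Reagents that add atoms: none
Why: LiAlH4 reduction of an ester to the primary alcohol, to which the tetrasubstituted β,γ-alkene is inert.

**Step 12**
Reactants: 16 primary alcohol
Product: 17 2-[(4aS,8aS)-2,5,5,8a-tetramethyl-3,4,4a,5,6,7,8,8a-octahydronaphthalen-1-yl]ethyl iodide
Conditions: I2, PPh3, imidazole, CH2Cl2, 0 °C to rt
Reagents that add atoms: iodine, II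
Why: Appel-type iodination by SN2 displacement of the oxyphosphonium ion at a primary carbon under near-neutral conditions that do not isomerise the alkene.

**Step 13**
Reactants: 17 primary iodide; 18 triethyl phosphonoacetate (2 equiv)
Product: 20 ethyl 2-(diethoxyphosphoryl)-4-[(4aS,8aS)-2,5,5,8a-tetramethyl-3,4,4a,5,6,7,8,8a-octahydronaphthalen-1-yl]butanoate (both C2 epimers), via sodium triethyl phosphonoacetate 19 (not isolated)
Conditions: 18, NaH, THF/DMF 1:1, 0 °C; then 17, 60 °C
Reagents that add atoms: none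
Why: SN2 C-alkylation of the stabilised phosphonoacetate anion with a primary iodide; the soft, weakly basic carbanion, used in excess to limit dialkylation, should substitute in preference to eliminating to the conjugated diene.

**Step 14**
Reactants: 20 alkylated phosphonoacetate; 21 3-(trimethylsilyl)prop-2-ynal
Product: 23 ethyl (2E)-2-{2-[(4aS,8aS)-2,5,5,8a-tetramethyl-3,4,4a,5,6,7,8,8a-octahydronaphthalen-1-yl]ethyl}-5-(trimethylsilyl)pent-2-en-4-ynoate, via sodium phosphonate carbanion 22 (not isolated)
Conditions: 20, NaH, THF, 0 °C; then 21, 0 °C to rt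
Reagents that add atoms: none
Why: Horner–Wadsworth–Emmons olefination of an α-alkylated phosphonoacetate under equilibrating sodium conditions should place the ester trans to the aldehyde residue, which sets the E geometry of C13=C14 (the future CH2OH trans to C15).

**Step 15**
Reactants: 23 enynoate
Product: 24 (2E)-2-{2-[(4aS,8aS)-2,5,5,8a-tetramethyl-3,4,4a,5,6,7,8,8a-octahydronaphthalen-1-yl]ethyl}-5-(trimethylsilyl)pent-2-en-4-yn-1-ol
Conditions: i-Bu2AlH (2.5 equiv), CH2Cl2, −78 to 0 °C
Reagents that add atoms: none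
Why: i-Bu2AlH reduces the conjugated ester 1,2 to the allylic alcohol, without conjugate reduction and without hydroalumination of the silylalkyne at low temperature.

**Step 16**
Reactants: 24 silyl enynol
Product: 25 (2E)-2-{2-[(4aS,8aS)-2,5,5,8a-tetramethyl-3,4,4a,5,6,7,8,8a-octahydronaphthalen-1-yl]ethyl}pent-2-en-4-yn-1-ol
Conditions: K2CO3 (cat.), MeOH, rt
Reagents that add atoms: none
Why: Carbonate-catalysed methanolysis cleaves the alkynyl C–Si bond selectively and frees the terminal alkyne.

**Step 17**
Reactants: 25 terminal enynol; 26 4-bromofuran-2(5H)-one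
Product: 27 4-[(3E)-4-(hydroxymethyl)-6-[(4aS,8aS)-2,5,5,8a-tetramethyl-3,4,4a,5,6,7,8,8a-octahydronaphthalen-1-yl]hex-3-en-1-yn-1-yl]furan-2(5H)-one
Conditions: PdCl2(PPh3)2 (divalent palladium precatalyst, 3 mol%), CuI (monovalent copper, 6 mol%), Et3N, THF, rt, degassed
Reagents that add atoms: none
Why: Sonogashira coupling of a terminal alkyne with an activated β-bromo enoate proceeds at room temperature; a tertiary amine is used so that no amine adds to the bromobutenolide, and the free alcohol is tolerated.

**Step 18**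
Reactants: 27 dienyne butenolide
Product: 28 target, 4-[(1Z,3E)-4-(hydroxymethyl)-6-[(4aS,8aS)-2,5,5,8a-tetramethyl-3,4,4a,5,6,7,8,8a-octahydronaphthalen-1-yl]hexa-1,3-dien-1-yl]furan-2(5H)-one
Conditions: Zn(Cu/Ag) (zinc dust activated with Cu(OAc)2 and AgNO3), MeOH/H2O 1:1, 25–40 °C, dark
Reagents that add atoms: none
Why: Activated zinc reduces conjugated alkynes by cis delivery of two hydrogens from the protic medium and should stop at the alkene, which sets the Z geometry of C15=C16 while the C13=C14 and butenolide alkenes stay in place.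

**Compound list**

1 | α-ionone, (3E)-4-(2,6,6-trimethylcyclohex-2-en-1-yl)but-3-en-2-one (racemic) | CC1=CCCC(C)(C)C1/C=C/C(C)=O | starting material
2 | α-ionol, (3E)-4-(2,6,6-trimethylcyclohex-2-en-1-yl)but-3-en-2-ol (four stereoisomers) | CC1=CCCC(C)(C)C1/C=C/C(C)O | intermediate
3 | rac-(2R*,3E)-4-[(1S*)-2,6,6-trimethylcyclohex-2-en-1-yl]but-3-en-2-yl 4-nitrobenzoate (racemate, (1S,2R) enantiomer drawn) | CC1=CCCC(C)(C)[C@@H]1/C=C/[C@@H](C)OC(=O)c2ccc(cc2)[N+](=O)[O-] | intermediate
4 | rac-(2R*,3E)-4-[(1S*)-2,6,6-trimethylcyclohex-2-en-1-yl]but-3-en-2-ol (racemate, (1S,2R) enantiomer drawn) | CC1=CCCC(C)(C)[C@@H]1/C=C/[C@@H](C)O | intermediate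
5 | (2R,3E)-4-[(1S)-2,6,6-trimethylcyclohex-2-en-1-yl]but-3-en-2-yl acetate | CC1=CCCC(C)(C)[C@@H]1/C=C/[C@@H](C)OC(C)=O | intermediate
6 | (2R,3E)-4-[(1S)-2,6,6-trimethylcyclohex-2-en-1-yl]but-3-en-2-ol (single enantiomer) | CC1=CCCC(C)(C)[C@@H]1/C=C/[C@@H](C)O | intermediate
7 | (S)-α-ionone, (3E)-4-[(1S)-2,6,6-trimethylcyclohex-2-en-1-yl]but-3-en-2-one | CC1=CCCC(C)(C)[C@@H]1/C=C/C(C)=O | intermediate
8 | triethyl({4-[(1S)-2,6,6-trimethylcyclohex-2-en-1-yl]but-2-en-2-yl}oxy)silane (E/Z) | CC1=CCCC(C)(C)[C@@H]1CC=C(C)O[Si](CC)(CC)CC | intermediate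
9 | (S)-dihydro-α-ionone, 4-[(1S)-2,6,6-trimethylcyclohex-2-en-1-yl]butan-2-one | CC1=CCCC(C)(C)[C@@H]1CCC(C)=O | intermediate
10 | methyl propiolate | C#CC(=O)OC | starting material
11 | lithium methyl propiolate (lithium 3-methoxy-3-oxoprop-1-yn-1-ide) | [Li+].[C-]#CC(=O)OC | intermediate
12 | lithium alkoxide of methyl 4-hydroxy-4-methyl-6-[(1S)-2,6,6-trimethylcyclohex-2-en-1-yl]hex-2-ynoate (both C4 epimers) | CC1=CCCC(C)(C)[C@@H]1CCC(C)([O-])C#CC(=O)OC.[Li+] | intermediate
13 | methyl 4-[(methoxycarbonyl)oxy]-4-methyl-6-[(1S)-2,6,6-trimethylcyclohex-2-en-1-yl]hex-2-ynoate (both C4 epimers) | CC1=CCCC(C)(C)[C@@H]1CCC(C)(OC(=O)OC)C#CC(=O)OC | intermediate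
14 | methyl 4-methyl-6-[(1S)-2,6,6-trimethylcyclohex-2-en-1-yl]hexa-2,3-dienoate (both allene epimers) | CC1=CCCC(C)(C)[C@@H]1CCC(C)=C=CC(=O)OC | intermediate
15 | methyl 2-[(4aS,8aS)-2,5,5,8a-tetramethyl-3,4,4a,5,6,7,8,8a-octahydronaphthalen-1-yl]acetate | CC1=C(CC(=O)OC)[C@@]2(C)CCCC(C)(C)[C@@H]2CC1 | intermediate
16 | 2-[(4aS,8aS)-2,5,5,8a-tetramethyl-3,4,4a,5,6,7,8,8a-octahydronaphthalen-1-yl]ethan-1-ol | CC1=C(CCO)[C@@]2(C)CCCC(C)(C)[C@@H]2CC1 | intermediate
17 | 2-[(4aS,8aS)-2,5,5,8a-tetramethyl-3,4,4a,5,6,7,8,8a-octahydronaphthalen-1-yl]ethyl iodide | CC1=C(CCI)[C@@]2(C)CCCC(C)(C)[C@@H]2CC1 | intermediate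
18 | triethyl phosphonoacetate | CCOC(=O)CP(=O)(OCC)OCC | starting material
19 | sodium triethyl phosphonoacetate (carbanion) | CCOC(=O)[CH-]P(=O)(OCC)OCC.[Na+] | intermediate
20 | ethyl 2-(diethoxyphosphoryl)-4-[(4aS,8aS)-2,5,5,8a-tetramethyl-3,4,4a,5,6,7,8,8a-octahydronaphthalen-1-yl]butanoate (both C2 epimers) | CC1=C(CCC(C(=O)OCC)P(=O)(OCC)OCC)[C@@]2(C)CCCC(C)(C)[C@@H]2CC1 | intermediate
21 | 3-(trimethylsilyl)prop-2-ynal | C[Si](C)(C)C#CC=O | starting material
22 | sodium carbanion of phosphonate 20 | CC1=C(CC[C-](C(=O)OCC)P(=O)(OCC)OCC)[C@@]2(C)CCCC(C)(C)[C@@H]2CC1.[Na+] | intermediate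
23 | ethyl (2E)-2-{2-[(4aS,8aS)-2,5,5,8a-tetramethyl-3,4,4a,5,6,7,8,8a-octahydronaphthalen-1-yl]ethyl}-5-(trimethylsilyl)pent-2-en-4-ynoate | CC1=C(CC/C(C(=O)OCC)=C\C#C[Si](C)(C)C)[C@@]2(C)CCCC(C)(C)[C@@H]2CC1 | intermediate
24 | (2E)-2-{2-[(4aS,8aS)-2,5,5,8a-tetramethyl-3,4,4a,5,6,7,8,8a-octahydronaphthalen-1-yl]ethyl}-5-(trimethylsilyl)pent-2-en-4-yn-1-ol | CC1=C(CC/C(CO)=C\C#C[Si](C)(C)C)[C@@]2(C)CCCC(C)(C)[C@@H]2CC1 | intermediate
25 | (2E)-2-{2-[(4aS,8aS)-2,5,5,8a-tetramethyl-3,4,4a,5,6,7,8,8a-octahydronaphthalen-1-yl]ethyl}pent-2-en-4-yn-1-ol | CC1=C(CC/C(CO)=C\C#C)[C@@]2(C)CCCC(C)(C)[C@@H]2CC1 | intermediate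
26 | 4-bromofuran-2(5H)-one | BrC1=CC(=O)OC1 | starting material
27 | 4-[(3E)-4-(hydroxymethyl)-6-[(4aS,8aS)-2,5,5,8a-tetramethyl-3,4,4a,5,6,7,8,8a-octahydronaphthalen-1-yl]hex-3-en-1-yn-1-yl]furan-2(5H)-one | CC1=C(CC/C(CO)=C\C#CC3=CC(=O)OC3)[C@@]2(C)CCCC(C)(C)[C@@H]2CC1 | intermediate
28 | 4-[(1Z,3E)-4-(hydroxymethyl)-6-[(4aS,8aS)-2,5,5,8a-tetramethyl-3,4,4a,5,6,7,8,8a-octahydronaphthalen-1-yl]hexa-1,3-dien-1-yl]furan-2(5H)-one | CC1=C(CC/C(=C\C=C/C2=CC(=O)OC2)CO)[C@@]2(C)CCCC(C)(C)[C@@H]2CC1 | target

**Step count and risks**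

Total step count: 18. Longest linear sequence: 18 steps (1 to 28); compounds 10, 18, 21 and 26 are bought.

Steps most likely to fail:

1. Step 10 (proposed new method). The hydrogen atom may go to the allenoate instead of the ring alkene. The C10 radical may be reduced before it cyclizes. Ring B may close to the cis ring fusion. The dienolate may be protonated at C8 instead of C11. Reversible hydrogen abstraction at C5 may erode the enantiopurity. Fallback (cation–olefin closure of ring B, known chemistry): it sets out from ketone 9. A Wittig reaction with the ylide of (2-carboxyethyl)triphenylphosphonium bromide (NaN(SiMe3)2, THF) would give (3E/Z)-4-methyl-6-[(1S)-2,6,6-trimethylcyclohex-2-en-1-yl]hex-3-enoic acid F1. ClSO3H in 2-nitropropane at −78 °C would protonate the ring alkene and close ring B with carboxyl trapping at C8 to give sclareolide F2, trans-fused and possibly accompanied by its C8 epimer; the low temperature is needed so that ring closure outruns proton loss from C5. H2SO4 in MeOH would then open the lactone with loss of the C9 proton and should give mainly the tetrasubstituted alkene ester 15, where the route resumes at step 11.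

2. Step 9. Reductive elimination may occur at the propargylic terminus and give the alkynoate, or free phosphine and amine may isomerise the allenoate to the conjugated 2,4-dienoate. Fallback (ketene Wittig route to the allene): it sets out from ketone 9. Reductive cyanation with tosylmethyl isocyanide and t-BuOK (DME/t-BuOH) would give 2-methyl-4-[(1S)-2,6,6-trimethylcyclohex-2-en-1-yl]butanenitrile F3. KOH in ethylene glycol at 150 °C would hydrolyse it to 2-methyl-4-[(1S)-2,6,6-trimethylcyclohex-2-en-1-yl]butanoic acid F4. Oxalyl chloride would give 2-methyl-4-[(1S)-2,6,6-trimethylcyclohex-2-en-1-yl]butanoyl chloride F5. Et3N with methyl (triphenylphosphoranylidene)acetate in CH2Cl2 would form the ketene and olefinate it to allenoate 14, where the route resumes at step 10.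

3. Step 18. The triene may be over-reduced, or the C15=C16 alkene may isomerise from Z to E during reduction or isolation. Fallback (stereoretentive coupling in place of semi-reduction): it sets out from terminal enynol 25, before the Sonogashira step. N-Iodosuccinimide with catalytic AgNO3 in acetone would give (2E)-5-iodo-2-{2-[(4aS,8aS)-2,5,5,8a-tetramethyl-3,4,4a,5,6,7,8,8a-octahydronaphthalen-1-yl]ethyl}pent-2-en-4-yn-1-ol F6. Diimide from 2-nitrobenzenesulfonyl hydrazide and Et3N would reduce the iodoalkyne to (2E,4Z)-5-iodo-2-{2-[(4aS,8aS)-2,5,5,8a-tetramethyl-3,4,4a,5,6,7,8,8a-octahydronaphthalen-1-yl]ethyl}penta-2,4-dien-1-ol F7. Stille coupling (Pd2(dba)3, AsPh3, CuI, DMF, rt) with 4-(tributylstannyl)furan-2(5H)-one F8, made from bromide 26 with Bu3SnSnBu3 and Pd(PPh3)4, would give target 28 with retention of the Z geometry.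

**Further compounds**

F1 | step 10 | (3E/Z)-4-methyl-6-[(1S)-2,6,6-trimethylcyclohex-2-en-1-yl]hex-3-enoic acid | CC1=CCCC(C)(C)[C@@H]1CCC(C)=CCC(=O)O
F2 | step 10 | sclareolide, (3aR,5aS,9aS,9bR)-3a,6,6,9a-tetramethyldecahydronaphtho[2,1-b]furan-2(1H)-one | C[C@]12CCCC(C)(C)[C@@H]1CC[C@@]3(C)OC(=O)C[C@H]23
F3 | step 9 | 2-methyl-4-[(1S)-2,6,6-trimethylcyclohex-2-en-1-yl]butanenitrile (both C2 epimers) | CC1=CCCC(C)(C)[C@@H]1CCC(C)C#N
F4 | step 9 | 2-methyl-4-[(1S)-2,6,6-trimethylcyclohex-2-en-1-yl]butanoic acid (both C2 epimers) | CC1=CCCC(C)(C)[C@@H]1CCC(C)C(=O)O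
F5 | step 9 | 2-methyl-4-[(1S)-2,6,6-trimethylcyclohex-2-en-1-yl]butanoyl chloride (both C2 epimers) | CC1=CCCC(C)(C)[C@@H]1CCC(C)C(=O)Cl
F6 | step 18 | (2E)-5-iodo-2-{2-[(4aS,8aS)-2,5,5,8a-tetramethyl-3,4,4a,5,6,7,8,8a-octahydronaphthalen-1-yl]ethyl}pent-2-en-4-yn-1-ol | CC1=C(CC/C(CO)=C\C#CI)[C@@]2(C)CCCC(C)(C)[C@@H]2CC1
F7 | step 18 | (2E,4Z)-5-iodo-2-{2-[(4aS,8aS)-2,5,5,8a-tetramethyl-3,4,4a,5,6,7,8,8a-octahydronaphthalen-1-yl]ethyl}penta-2,4-dien-1-ol | CC1=C(CC/C(CO)=C\C=C/I)[C@@]2(C)CCCC(C)(C)[C@@H]2CC1
F8 | step 18 | 4-(tributylstannyl)furan-2(5H)-one | CCCC[Sn](CCCC)(CCCC)C1=CC(=O)OC1
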